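**Plan**
- Retrosynthetic cuts, in order: the O7–Si bond; the ring B C3'–alkenyl bond (Heck); the C2–C3 bond of ring C (1,3 O-to-C shift, which turns the chromanone back into a 2-aryl-4-methylidene-1,3-benzodioxine); the methylidene C=C (back to a lactone C=O); the two acetal C2–O bonds (ring B aldehyde plus 2,4-dihydroxybenzoic acid); the ring B C5'–prenyl bond, O-methyl and C5'–I bonds.
- Enabling feature: in ring C the unit O1–C2–C3–C4(=O) has C2 at the oxidation level of the ring B aldehyde carbon. Bound to O1 and to the enol oxygen of C4 it is an O,O-acetal, which holds C3 within reach of C2 so that the C2–C3 bond can form by intramolecular oxygen-to-carbon migration.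
- Forward order: the ring B aldehyde is built first (iodination, methylation, prenyl Suzuki coupling). It is condensed with the ring A acid to a 1,3-benzodioxin-4-one, a temporary hetero ring, which is methylenated. The rearrangement then converts that ring into ring C, and Heck coupling and desilylation finish the chain.
- Stereochemistry: C2 is the only stereocentre. It is set in the rearrangement by a chiral counteranion acting on a planar oxocarbenium ion, so the racemic acetal converges on the 2S ketone. The E-alkene comes from the syn-insertion/syn-elimination course of the Heck reaction.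

Key step: step 7

Assumption: the sense of induction of the chiral acid in step 7 cannot be derived from precedent, so the catalyst antipode (both are accessible from the two BINOL enantiomers) that leads to the 2S ketone is taken to be identified in a first screen. "Prenyl" means 3-methylbut-2-en-1-yl throughout.

Step 1
Reactants: 1 3-bromo-4-hydroxybenzaldehyde
Product: 2 3-bromo-4-hydroxy-5-iodobenzaldehyde
Conditions: NIS, AcOH, rt
Reagents that add atoms: N-iodosuccinimide, O=C1CCC(=O)N1I
Why: Electrophilic aromatic iodination, directed by the hydroxyl group to its only free ortho position since the para position carries the formyl group.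

Step 2
Reactants: 2 3-bromo-4-hydroxy-5-iodobenzaldehyde
Product: 3 3-bromo-5-iodo-4-methoxybenzaldehyde
Conditions: MeI, K2CO3, DMF, rt
Reagents that add atoms: iodomethane, CI
Why: Williamson ether synthesis on an acidic di-ortho-halogenated phenol, which should alkylate cleanly on oxygen under carbonate conditions that leave the aldehyde untouched.

Step 3
Reactants: 3 3-bromo-5-iodo-4-methoxybenzaldehyde; 4 prenylboronic acid pinacol ester
Product: 5 3-bromo-4-methoxy-5-(3-methylbut-2-en-1-yl)benzaldehyde
Conditions: PdCl2(dppf) (5 mol %), CsF, THF, 65 °C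
Reagents that add atoms: none
Why: Suzuki–Miyaura coupling in which zerovalent palladium should insert into the C–I bond far faster than into the C–Br bond, and the allylpalladium species formed on transmetalation should equilibrate to its less hindered primary terminus before reductive elimination, delivering the linear prenyl group with bromide and aldehyde intact.

Step 4
Reactants: 6 2,4-dihydroxybenzoic acid; 5 3-bromo-4-methoxy-5-(3-methylbut-2-en-1-yl)benzaldehyde
Product: 9 (±)-2-[3-bromo-4-methoxy-5-(3-methylbut-2-en-1-yl)phenyl]-7-hydroxy-4H-1,3-benzodioxin-4-one, via trimethylsilyl 2,4-bis(trimethylsilyloxy)benzoate 7 (not isolated), via 7-trimethylsilyloxy-1,3-benzodioxin-4-one 8 (not isolated)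
Conditions: HN(SiMe3)2, TMSCl (cat.), CH2Cl2, 40 °C, then evaporate; 5, TMSOTf (10 mol %), CH2Cl2, −78 to −20 °C; aq. citric acid, THF, 0 °C
Reagents that add atoms: none
Why: Noyori-type silyl-transfer acetalisation of a silyl ester/silyl ether pair with an aldehyde, driven by loss of hexamethyldisiloxane, should close the acyl acetal at low temperature without protic acid so that the prenyl alkene survives; the acetal carbon forms as a racemate that step 7 erases, and the labile aryl trimethylsilyl ether is hydrolysed on the mildly acidic work-up.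

Step 5
Reactants: 9 (±)-2-[3-bromo-4-methoxy-5-(3-methylbut-2-en-1-yl)phenyl]-7-hydroxy-4H-1,3-benzodioxin-4-one
Product: 10 (±)-2-[3-bromo-4-methoxy-5-(3-methylbut-2-en-1-yl)phenyl]-7-(triisopropylsilyloxy)-4H-1,3-benzodioxin-4-one
Conditions: TIPSCl, imidazole, DMF, rt
Reagents that add atoms: chlorotriisopropylsilane, CC(C)[Si](Cl)(C(C)C)C(C)C
Why: Silylation of the only free phenol under imidazole catalysis, conditions that benzodioxinone acyl acetals tolerate, gives a robust aryl silyl ether that removes the acidic proton before the organotitanium and acid steps.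

Step 6
Reactants: 10 (±)-2-[3-bromo-4-methoxy-5-(3-methylbut-2-en-1-yl)phenyl]-7-(triisopropylsilyloxy)-4H-1,3-benzodioxin-4-one
Product: 11 (±)-2-[3-bromo-4-methoxy-5-(3-methylbut-2-en-1-yl)phenyl]-4-methylidene-7-(triisopropylsilyloxy)-4H-1,3-benzodioxine
Conditions: Cp2TiMe2 (2.5 equiv), toluene/THF, 65 °C, dark; filtration through basic alumina (1% Et3N)
Reagents that add atoms: dimethyltitanocene Cp2TiMe2, C[Ti](C)(C1C=CC=C1)C1C=CC=C1
Why: Petasis methylenation, in which thermally generated Cp2Ti=CH2 undergoes [2+2] cycloaddition and cycloreversion with the lactone carbonyl as it does with 1,3-dioxan-4-ones, and which, being free of aluminium Lewis acids, should not trigger a premature racemic rearrangement of the acid-labile enol acetal.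

Step 7
Reactants: 11 (±)-2-[3-bromo-4-methoxy-5-(3-methylbut-2-en-1-yl)phenyl]-4-methylidene-7-(triisopropylsilyloxy)-4H-1,3-benzodioxine
Product: 12 (2S)-2-[3-bromo-4-methoxy-5-(3-methylbut-2-en-1-yl)phenyl]-7-(triisopropylsilyloxy)-2,3-dihydro-4H-chromen-4-one
Conditions: chiral imidodiphosphorimidate Brønsted acid (3,3'-diaryl-BINOL-derived, N-triflyl; 5 mol %), 5 Å molecular sieves, toluene, −40 °C
Reagents that add atoms: none
Why: Proposed new method: the acid protonates the enol-ether oxygen O3 (protonation at the methylidene carbon is reversible and leads to the same ion), the C2–O3 bond ionises to an aryloxy-stabilised benzylic oxocarbenium ion paired with the chiral anion while ring A carries the freed aryl ketone enol, and the enol carbon then attacks C2 to form C2–C3 and, after proton return to the anion, the C4 ketone. The closest known reactions are the Lewis-acid Petasis–Ferrier rearrangement of 4-methylidene-1,3-dioxanes to tetrahydropyran-4-ones and the chiral phosphoric acid-catalysed aza-Petasis–Ferrier rearrangement of hemiaminal vinyl ethers, both 1,3 O-to-C shifts through the same kind of cation/enol pair. Ring C closes in a 6-(enolendo)-endo-trig mode. The only stereocentre, C2, is set by the confined chiral counteranion, which shields one face of the planar oxocarbenium ion; because ionisation erases the acetal centre, both enantiomers of 11 should converge on (S)-12 with the catalyst antipode chosen for the 2S sense. The step needs C2–O3 rather than C2–O1 ionisation, C- rather than O-recombination and no hydrolysis: the unwanted ionisation and O-recombination are reversible whereas C–C bond formation gains an aryl ketone and is not, the 7-silyloxy group para to C4a raises the nucleophilicity of the enol, the ring B aryl group has no ortho substituent to block C2, and sieves plus low temperature keep out water and prevent protonation of the prenyl alkene.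

Step 8
Reactants: 12 (2S)-2-[3-bromo-4-methoxy-5-(3-methylbut-2-en-1-yl)phenyl]-7-(triisopropylsilyloxy)-2,3-dihydro-4H-chromen-4-one; 13 2-methylbut-3-en-2-ol
Product: 14 (2S)-2-{3-[(1E)-3-hydroxy-3-methylbut-1-en-1-yl]-4-methoxy-5-(3-methylbut-2-en-1-yl)phenyl}-7-(triisopropylsilyloxy)-2,3-dihydro-4H-chromen-4-one
Conditions: Pd(P(t-Bu)3)2 (3 mol %), Cy2NMe, 1,4-dioxane, 45 °C
Reagents that add atoms: none
Why: Mizoroki–Heck reaction in which oxidative addition of the aryl bromide to zerovalent palladium, insertion of the terminal alkene with aryl transfer to CH2 and syn β-hydride elimination (only the benzylic hydrogens are available) should give the E-styrenyl carbinol, while the hindered amine at 45 °C is too weak a base to open ring C by retro-oxa-Michael reaction, so C2 should keep its configuration.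

Step 9
Reactants: 14 (2S)-2-{3-[(1E)-3-hydroxy-3-methylbut-1-en-1-yl]-4-methoxy-5-(3-methylbut-2-en-1-yl)phenyl}-7-(triisopropylsilyloxy)-2,3-dihydro-4H-chromen-4-one
Product: 15 (2S)-7-hydroxy-2-{3-[(1E)-3-hydroxy-3-methylbut-1-en-1-yl]-4-methoxy-5-(3-methylbut-2-en-1-yl)phenyl}-2,3-dihydro-4H-chromen-4-one
Conditions: Bu4NF, AcOH (1:1), THF, 0 °C
Reagents that add atoms: none
Why: Fluoride-mediated desilylation of the aryl silyl ether, driven by Si–F bond formation and buffered with acetic acid so that neither phenoxide-induced retro-oxa-Michael racemisation at C2 nor loss of the tertiary allylic alcohol should set in.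

**Compound list**
1 | 3-bromo-4-hydroxybenzaldehyde | O=Cc1ccc(O)c(Br)c1 | starting material
2 | 3-bromo-4-hydroxy-5-iodobenzaldehyde | O=Cc1cc(Br)c(O)c(I)c1 | intermediate
3 | 3-bromo-5-iodo-4-methoxybenzaldehyde | COc1c(Br)cc(C=O)cc1I | intermediate
4 | prenylboronic acid pinacol ester | CC(C)=CCB1OC(C)(C)C(C)(C)O1 | starting material
5 | 3-bromo-4-methoxy-5-(3-methylbut-2-en-1-yl)benzaldehyde | COc1c(Br)cc(C=O)cc1CC=C(C)C | intermediate
6 | 2,4-dihydroxybenzoic acid | O=C(O)c1ccc(O)cc1O | starting material
7 | trimethylsilyl 2,4-bis(trimethylsilyloxy)benzoate | C[Si](C)(C)OC(=O)c1ccc(O[Si](C)(C)C)cc1O[Si](C)(C)C | intermediate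
8 | (±)-2-[3-bromo-4-methoxy-5-(3-methylbut-2-en-1-yl)phenyl]-7-(trimethylsilyloxy)-4H-1,3-benzodioxin-4-one | COc1c(Br)cc(C2OC(=O)c3ccc(O[Si](C)(C)C)cc3O2)cc1CC=C(C)C | intermediate
9 | (±)-2-[3-bromo-4-methoxy-5-(3-methylbut-2-en-1-yl)phenyl]-7-hydroxy-4H-1,3-benzodioxin-4-one | COc1c(Br)cc(C2OC(=O)c3ccc(O)cc3O2)cc1CC=C(C)C | intermediate
10 | (±)-2-[3-bromo-4-methoxy-5-(3-methylbut-2-en-1-yl)phenyl]-7-(triisopropylsilyloxy)-4H-1,3-benzodioxin-4-one | COc1c(Br)cc(C2OC(=O)c3ccc(O[Si](C(C)C)(C(C)C)C(C)C)cc3O2)cc1CC=C(C)C | intermediate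
11 | (±)-2-[3-bromo-4-methoxy-5-(3-methylbut-2-en-1-yl)phenyl]-4-methylidene-7-(triisopropylsilyloxy)-4H-1,3-benzodioxine | COc1c(Br)cc(C2OC(=C)c3ccc(O[Si](C(C)C)(C(C)C)C(C)C)cc3O2)cc1CC=C(C)C | intermediate
12 | (2S)-2-[3-bromo-4-methoxy-5-(3-methylbut-2-en-1-yl)phenyl]-7-(triisopropylsilyloxy)-2,3-dihydro-4H-chromen-4-one | COc1c(Br)cc([C@@H]2CC(=O)c3ccc(O[Si](C(C)C)(C(C)C)C(C)C)cc3O2)cc1CC=C(C)C | intermediate
13 | 2-methylbut-3-en-2-ol | C=CC(C)(C)O | starting material
14 | (2S)-2-{3-[(1E)-3-hydroxy-3-methylbut-1-en-1-yl]-4-methoxy-5-(3-methylbut-2-en-1-yl)phenyl}-7-(triisopropylsilyloxy)-2,3-dihydro-4H-chromen-4-one | COc1c(/C=C/C(C)(C)O)cc([C@@H]2CC(=O)c3ccc(O[Si](C(C)C)(C(C)C)C(C)C)cc3O2)cc1CC=C(C)C | intermediate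
15 | (2S)-7-hydroxy-2-{3-[(1E)-3-hydroxy-3-methylbut-1-en-1-yl]-4-methoxy-5-(3-methylbut-2-en-1-yl)phenyl}-2,3-dihydro-4H-chromen-4-one | COc1c(/C=C/C(C)(C)O)cc([C@@H]2CC(=O)c3ccc(O)cc3O2)cc1CC=C(C)C | target

Total step count: 9. Longest linear sequence: 9 steps (1 to 15); the ring A acid 6 joins at step 4.

**Steps most likely to fail**

Step 7. The ion pair may give poor enantioface discrimination, or the enol acetal may be diverted by protonation and hydrolytic cleavage before the C–C bond forms. The fallback is a classical aldol route with resolution; it sets out from aldehyde 5 and returns at 12. 2',4'-Dihydroxyacetophenone is silylated at its non-chelated hydroxyl (TIPSCl, imidazole) to 1-[2-hydroxy-4-(triisopropylsilyloxy)phenyl]ethan-1-one F1. Its dilithio derivative (LiN(SiMe3)2, 2.2 equiv, THF, −78 °C) is added to 5 to give the racemic aldol 3-[3-bromo-4-methoxy-5-(3-methylbut-2-en-1-yl)phenyl]-3-hydroxy-1-[2-hydroxy-4-(triisopropylsilyloxy)phenyl]propan-1-one F2. Intramolecular Mitsunobu etherification (PPh3, DIAD, THF, 0 °C) closes ring C to the racemic chromanone, (±)-2-[3-bromo-4-methoxy-5-(3-methylbut-2-en-1-yl)phenyl]-7-(triisopropylsilyloxy)-2,3-dihydro-4H-chromen-4-one F3. Kinetic resolution by Noyori–Ikariya transfer hydrogenation (RuCl(p-cymene)[(R,R)-TsDPEN], HCO2H/Et3N, EtOAc, rt) is expected to reduce the 2R ketone to the cis alcohol (2R,4R)-2-[3-bromo-4-methoxy-5-(3-methylbut-2-en-1-yl)phenyl]-7-(triisopropylsilyloxy)-3,4-dihydro-2H-chromen-4-ol F4 and to leave (S)-12, which is separated and carried into step 8.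

Step 4. The aryl silyl ether is a weak nucleophile, so acetalisation may stall, or the Lewis acid may consume the prenyl alkene through Prins-type addition to the activated aldehyde. The fallback closes the acetal lactone before the prenyl group is present; it sets out from 3 and 6 and returns at 9. Anhydride-mediated condensation of 6 with 3 (TFAA, TFA, 0 °C to rt, then aqueous NaHCO3 to cleave the aryl trifluoroacetate) should give (±)-2-(3-bromo-5-iodo-4-methoxyphenyl)-7-hydroxy-4H-1,3-benzodioxin-4-one F5. Iodide-selective Suzuki–Miyaura coupling with 4 (PdCl2(dppf), anhydrous CsF, THF, 65 °C) then installs the prenyl group to give 9.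

Step 8. The amine base may open and reclose ring C by retro-oxa-Michael reaction and so erode the C2 configuration, or oxidative addition at the electron-rich ortho-methoxy bromide may be slow. The fallback is a base-free Stille coupling; it sets out from 12 and returns at 14. Hydrostannylation of 2-methylbut-3-yn-2-ol (Bu3SnH, PdCl2(PPh3)2 cat., THF) gives (E)-2-methyl-4-(tributylstannyl)but-3-en-2-ol F6. Coupling of F6 with 12 (Pd(PPh3)4, toluene, 90 °C, no base) should give 14 with the alkene geometry carried over from the stannane.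

**Further compounds**
F1 | step 7 | 1-[2-hydroxy-4-(triisopropylsilyloxy)phenyl]ethan-1-one | CC(=O)c1ccc(O[Si](C(C)C)(C(C)C)C(C)C)cc1O
F2 | step 7 | (±)-3-[3-bromo-4-methoxy-5-(3-methylbut-2-en-1-yl)phenyl]-3-hydroxy-1-[2-hydroxy-4-(triisopropylsilyloxy)phenyl]propan-1-one | COc1c(Br)cc(C(O)CC(=O)c2ccc(O[Si](C(C)C)(C(C)C)C(C)C)cc2O)cc1CC=C(C)C
F3 | step 7 | (±)-2-[3-bromo-4-methoxy-5-(3-methylbut-2-en-1-yl)phenyl]-7-(triisopropylsilyloxy)-2,3-dihydro-4H-chromen-4-one | COc1c(Br)cc(C2CC(=O)c3ccc(O[Si](C(C)C)(C(C)C)C(C)C)cc3O2)cc1CC=C(C)C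
F4 | step 7 | (2R,4R)-2-[3-bromo-4-methoxy-5-(3-methylbut-2-en-1-yl)phenyl]-7-(triisopropylsilyloxy)-3,4-dihydro-2H-chromen-4-ol | COc1c(Br)cc([C@H]2C[C@@H](O)c3ccc(O[Si](C(C)C)(C(C)C)C(C)C)cc3O2)cc1CC=C(C)C
F5 | step 4 | (±)-2-(3-bromo-5-iodo-4-methoxyphenyl)-7-hydroxy-4H-1,3-benzodioxin-4-one | COc1c(Br)cc(C2OC(=O)c3ccc(O)cc3O2)cc1I
F6 | step 8 | (E)-2-methyl-4-(tributylstannyl)but-3-en-2-ol | CCCC[Sn](CCCC)(CCCC)/C=C/C(C)(C)O
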